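The readings were computed for substances that don't exist; noise was put on by code.

The product in the oak flask sits on a flat line from its first reading, and the height of that line, taken per enzyme charged, is the number we want to carry. In oak, which is the flask asked about, a free enzyme turns starting material, dissolving from a solid substrate, and second substrate into product, at 25 °C.

common to all: solid substrate 20 mM; free enzyme 4.6 µM; temperature 25 °C

| flask | second substrate | remark | time |
|---|---|---|---|
| oak | 60 mM | the very flask that is asked about, followed so far |  |
| elm | 30 mM | run made earlier |  |
| flask | 60.0 mM |  | 20 min |

oak run (percent of the solid substrate charged)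

| time / min | product / % | solid substrate / % |
|---|---|---|
| 3.00 | 53 | 39 |
| 6.00 | 53 | 36 |
| 10.0 | 55 | 38 |
| 12.0 | 51 | 35 |
| 15.0 | 55 | 35 |
| 20.0 | 52 | 36 |

elm run (percent of the solid substrate charged)

| time / s | product / % | solid substrate / % |
|---|---|---|
| 20.0 | 10 | 79 |
| 40.0 | 18 | 74 |
| 60.0 | 24 | 67 |
| 80.0 | 28 | 58 |
| 90.0 | 30 | 56 |
| 120 | 36 | 56 |

(each reading ± 2 percentage points)

- winter: at 20 min take out 90% of the product then present, then wait 10 min
- spring: at 20 min add second substrate, 100% of the amount charged, then wait 10 min
- dusk: at 20 min raise the temperature by 10 K, then wait 10 min
- summer: at 20 min add free enzyme, 100% of the amount charged, then wait 10 min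
- midnight: change nothing and wait 10 min more

1. product, in percent of the solid substrate first charged, at 20 min
2. the remedy with the largest gain of product, or "none" below 2 percentage points (winter / spring / dusk / summer / midnight / none)
3. product present, with what was taken out counted in, in percent of the solid substrate first charged, after spring
4. product present, with what was taken out counted in, in percent of the solid substrate first charged, after dusk

- given per volume of solution although it is solid: solid substrate
- what is taken out of product is counted as made
- the numbers in the tables scatter with a standard deviation of 2 percentage points
- what may be going on: free enzyme -> unfolded enzyme; starting material + free enzyme <-> starting complex; second substrate + starting complex <-> ternary complex; ternary complex -> free enzyme + product; solid substrate <-> starting material; second substrate + starting complex -> spent catalyst A; free enzyme -> spent catalyst B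
- at the start none of the solid substrate is in solution
- additions bring no volume worth counting
- the earlier runs do not show what temperature does; that part of a forecast is a guess

We read the flask as a ladder of times, from what is over first to what is over last. Dissolving comes first: at 20.0 s in the elm run, solid and product leave a gap of 11.0% of the charge, and oak's last readings leave 12.0%, so, as far as the scatter lets us read, a dissolved level is reached early and stays.

Next comes the making of product, which in elm is still climbing at 120 s: elm's first reading gives an average pace of 21.7 /s per enzyme charged.

Then comes the catalyst's end. Oak's product readings average 53.2%, while 36% stands as solid at 20.0 min and, by subtraction, 82.3% of the second substrate remains. Both reagents are still present in these amounts, so we take it that the catalyst has stopped. We call the product made per enzyme charged the turnover budget (the turnover number), 2310. At elm's early pace, read at 30 mM of second substrate and not at oak's 60 mM, we estimate that this budget lasts 1.77 min, which is less than the 3.00 min of oak's first reading.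

The last rung is our waiting, and 20 min is far longer than that life. So we commit to 53.2% now, and to the same after winter, spring, midnight and dusk, though the temperature is a guess.

If the fresh enzyme in summer earns the same budget, it brings 53.2% of the charge. Putting that back in, the room is 46.8%, which is less, so solid substrate, counted with what has dissolved, becomes the limiting reagent and we expect a gain near 46.8%.

The forecast gave 53.2% (51.8% to 54.6%), summer as best, and 53.2% after spring and 53.2% after dusk, saying “The reaction has therefore stopped because the catalyst is dead, not for lack of reagents.”

Oak gives 52.6%, with summer best at a gain of 46 percentage points, and 52.6% after spring and 52.6% after dusk.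

    free enzyme → unfolded enzyme (k = 4.80 × 10⁻⁴ /s, Ea = 285 kJ/mol)
    starting material + free enzyme ⇌ starting complex (K = 100 /M, k = 9.40 × 10⁵ /M/s, Ea = 20.0 kJ/mol, ΔH = 1.00 kJ/mol)
    second substrate + starting complex ⇌ ternary complex (K = 23.0 /M, k = 26000 /M/s, Ea = 20.0 kJ/mol, ΔH = 1.00 kJ/mol)
    ternary complex → free enzyme + product (k = 360 /s, Ea = 46.0 kJ/mol)
    solid substrate ⇌ starting material, rate k5*(cs5 - [starting material]) while solid is left; crystals form when [starting material] > cs5 (solubility = 2.20 mM, k = 1.20 /s)
    second substrate + starting complex → spent catalyst A (k = 2.00 /M/s, Ea = 58.0 kJ/mol)
    free enzyme → spent catalyst B (k = 0.00760 /s, Ea = 86.0 kJ/mol)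
    (constants at 25 °C)

Oak's result makes the budget 2290, and summer's gain stands against our room of 46.8%. The same reckoning on the neighbour, oak's charge run at 40 °C, turns its 13.9% of product into a budget of 602, a quarter of oak's 2310. There, at 20.0 min, 86% of the solid substrate charged is still present, solid or dissolved, and free enzyme is down to 0%. Unfolded enzyme holds 54.1% of that neighbour's catalyst, against 1.61% in oak.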